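The heptane chain is numbered C1 (oxane carbon bearing ring B) to C7 (benzylic carbon of ring A); the oxane oxygen bridges C1 and C5. Since C5 carries both this oxygen and the C6–C7 arm, the ring O–C5 bond and the C6–C7 bond are cut together. Forward, a palladium-mediated oxycarbonylation lets the C1 hydroxyl add to a terminal C5=C6 alkene while carbon monoxide and methanol cap C6 as a methyl ester (C7), closing the oxane and fixing C5 cis to C1 and C3. The substrate is an anti-1,3-diol derivative, a 1-aryl-hex-5-en-1-ol with free benzylic C1–OH and silylated C3–OH, assembled by two asymmetric allylations.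

Key step: step 8

Remark: the catalytic cycle of step 8 releases hydrogen chloride, so that step is buffered with NaOAc. Ar denotes 3,4-bis(benzyloxy)-5-methoxyphenyl (protected ring B). Oxane locants are C2 for the side-chain carbon and C6 for the Ar-bearing carbon. The C2 descriptor changes between 16, 17, 18 and 22 only because CIP priorities change; the ring stays all-cis throughout.

Step 1
Reactants: 1 3,4-dihydroxy-5-methoxybenzaldehyde (5-hydroxyvanillin)
Product: 2 3,4-bis(benzyloxy)-5-methoxybenzaldehyde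
Conditions: BnBr (2.4 equiv), K2CO3, DMF, 60 °C
Reagents that add atoms: benzyl bromide, BrCc1ccccc1
Why: Williamson ether synthesis, in which both catechol phenoxides are alkylated by the reactive benzylic bromide under carbonate conditions that leave the aldehyde untouched, giving phenol protection that is removed in one hydrogenolysis at the end.

Step 2
Reactants: 2 3,4-bis(benzyloxy)-5-methoxybenzaldehyde; 3 allylboronic acid pinacol ester
Product: 5 (1S)-1-[3,4-bis(benzyloxy)-5-methoxyphenyl]but-3-en-1-ol, via pinacol borate ester 4 (not isolated)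
Conditions: (S)-TRIP phosphoric acid [(S)-3,3'-bis(2,4,6-triisopropylphenyl)-1,1'-binaphthyl-2,2'-diyl hydrogen phosphate] (5 mol %), toluene, −30 °C; aq. NaHCO3 work-up
Reagents that add atoms: none
Why: Chiral phosphoric acid-catalysed allylboration of an aromatic aldehyde, in which the acid hydrogen-bonds to the boronate oxygen and the formyl hydrogen in a closed chair transition state and the (S)-configured catalyst should expose the Si face of the carbonyl, so that C1 is formed with S configuration.

Step 3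
Reactants: 5 (1S)-1-Ar-but-3-en-1-ol
Product: 6 {[(1S)-1-Ar-but-3-en-1-yl]oxy}triethylsilane
Conditions: TESCl, imidazole, DMF, 0 °C to rt
Reagents that add atoms: chlorotriethylsilane, CC[Si](CC)(CC)Cl
Why: Standard silyl ether formation with a silyl chloride and imidazole; the triethylsilyl group is a temporary mask that survives oxidative cleavage and allylboration but is cleaved more readily than the tert-butyldimethylsilyl group introduced later.

Step 4
Reactants: 6 {[(1S)-1-Ar-but-3-en-1-yl]oxy}triethylsilane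
Product: 8 (3S)-3-Ar-3-(triethylsilyloxy)propanal, via vicinal diol 7 (not isolated)
Conditions: OsO4 (2 mol %), NaIO4 (4 equiv), 2,6-lutidine, dioxane/H2O 3:1, rt
Reagents that add atoms: osmium tetroxide, O=[Os](=O)(=O)=O; NaIO4, [Na+].[O-]I(=O)(=O)=O
Why: Lemieux–Johnson oxidation, in which catalytic dihydroxylation of the only alkene and periodate glycol cleavage in the same flask remove the terminal carbon without touching the electron-rich arene or the benzyl ethers (the reason ozone is avoided), while the lutidine buffer suppresses β-elimination of the silyloxy group and C1 is not affected.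

Step 5
Reactants: 8 (3S)-3-Ar-3-(triethylsilyloxy)propanal; 9 (+)-B-allyldiisopinocampheylborane [(+)-Ipc2B(allyl), the enantiomer derived from (−)-α-pinene]
Product: 11 (4R,6S)-6-Ar-6-(triethylsilyloxy)hex-1-en-4-ol, via diisopinocampheylborinate 10 (not isolated)
Conditions: 9 (1.3 equiv), Et2O, −78 °C; then aq. NaOH, H2O2, 0 °C to rt
Reagents that add atoms: none
Why: Brown allylation through a closed chair transition state, in which the isopinocampheyl groups of the (−)-α-pinene-derived reagent direct the allyl group to the Re face of the aldehyde, so that reagent control, which outweighs the weak 1,3-induction of a β-silyloxy group, should set the new carbinol centre (chain C3) as R, anti to C1.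

Step 6
Reactants: 11 (4R,6S)-6-Ar-6-(triethylsilyloxy)hex-1-en-4-ol
Product: 12 (4R,6S)-6-Ar-4-(tert-butyldimethylsilyloxy)-6-(triethylsilyloxy)hex-1-ene
Conditions: TBSOTf, 2,6-lutidine, CH2Cl2, −78 to 0 °C
Reagents that add atoms: tert-butyldimethylsilyl triflate, CC(C)(C)[Si](C)(C)OS(=O)(=O)C(F)(F)F
Why: Silylation of a secondary alcohol with a silyl triflate and a non-nucleophilic base is fast at low temperature and leaves the triethylsilyl ether and the alkene unchanged.

Step 7
Reactants: 12 (4R,6S)-6-Ar-4-(tert-butyldimethylsilyloxy)-6-(triethylsilyloxy)hex-1-ene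
Product: 13 (1S,3R)-1-[3,4-bis(benzyloxy)-5-methoxyphenyl]-3-(tert-butyldimethylsilyloxy)hex-5-en-1-ol (1,3-anti)
Conditions: PPTS (0.2 equiv), EtOH/CH2Cl2 1:1, 0 °C
Reagents that add atoms: none
Why: Selective acid-catalysed solvolysis of a silyl ether, in which the less hindered triethylsilyl ether is cleaved far faster than the tert-butyldimethylsilyl ether and the pyridinium acid is too weak to ionise the benzylic C1–O bond, so only the C1 hydroxyl is released.

Step 8
Reactants: 13 (1S,3R)-1-Ar-3-(tert-butyldimethylsilyloxy)hex-5-en-1-ol; 14 carbon monoxide; 15 methanol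
Product: 16 methyl 2-[(2R,4R,6S)-6-[3,4-bis(benzyloxy)-5-methoxyphenyl]-4-(tert-butyldimethylsilyloxy)oxan-2-yl]acetate (all-cis)
Conditions: PdCl2(MeCN)2 (10 mol %), CuCl2 (3 equiv), NaOAc (3 equiv), CO (1 atm), MeOH/MeCN 1:1, rt
Reagents that add atoms: none
Why: Divalent palladium coordinates the terminal C5=C6 alkene, the free C1 hydroxyl adds anti to the metal at the internal carbon C5, the primary alkylpalladium at C6 inserts CO, and methanol cleaves the acylpalladium to the methyl ester while CuCl2 reoxidises the zerovalent palladium that is released. The closest known reaction type is the intramolecular alkoxypalladation–methoxycarbonylation of hex-5-en-1-ols (Semmelhack reaction), which is established for 2,6-cis-oxanes. The oxane closes in a 6-exo-trig mode. The new C5 stereocentre is set under substrate control by a chair-like transition state in which the C1 aryl group, the C3 silyloxy group and the palladium-bound alkene are all equatorial, so the anti relationship of C1 and C3 is translated into the all-cis ring. The step needs 6-exo oxypalladation instead of 7-endo attack, carbonylation instead of β-hydride elimination, and a single nucleophilic oxygen: Markovnikov attack on a monosubstituted alkene and the ring size secure the first, the CO atmosphere traps the primary alkylpalladium (whose only β-hydrogen sits on C5) before it eliminates, and the silyl group on the C3 oxygen leaves the C1 hydroxyl as the only nucleophile. Hydrogen chloride is formed in the cycle, so NaOAc is added to protect the benzylic C1–O bond and the silyl ether.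

Step 9
Reactants: 16 methyl 2-[(2R,4R,6S)-6-Ar-4-(tert-butyldimethylsilyloxy)oxan-2-yl]acetate
Product: 17 2-[(2S,4R,6S)-6-Ar-4-(tert-butyldimethylsilyloxy)oxan-2-yl]ethan-1-ol (all-cis)
Conditions: LiAlH4, THF, 0 °C
Reagents that add atoms: none
Why: Hydride reduction of an ester to the primary alcohol, to which silyl, benzyl and cyclic ethers are inert at 0 °C and in which no stereocentre takes part.

Step 10
Reactants: 17 2-[(2S,4R,6S)-6-Ar-4-(tert-butyldimethylsilyloxy)oxan-2-yl]ethan-1-ol
Product: 18 (2R,4R,6S)-6-Ar-4-(tert-butyldimethylsilyloxy)-2-(2-iodoethyl)oxane (all-cis)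
Conditions: I2, PPh3, imidazole, CH2Cl2, 0 °C to rt
Reagents that add atoms: iodine, II
Why: Appel-type iodination, in which the alkoxyphosphonium ion of the primary alcohol is displaced by iodide in an SN2 step under nearly neutral conditions that the silyl ether and the benzylic ring C–O bond tolerate.

Step 11
Reactants: 19 4-bromo-2-methoxyphenol
Product: 20 1-(benzyloxy)-4-bromo-2-methoxybenzene
Conditions: BnBr, K2CO3, DMF, rt
Reagents that add atoms: benzyl bromide, BrCc1ccccc1
Why: Williamson ether synthesis on a simple phenol, which removes the acidic proton that would quench the organozinc of the next step and installs a group that leaves in the final hydrogenolysis.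

Step 12
Reactants: 18 (2R,4R,6S)-6-Ar-4-(tert-butyldimethylsilyloxy)-2-(2-iodoethyl)oxane; 20 1-(benzyloxy)-4-bromo-2-methoxybenzene
Product: 22 (2S,4R,6S)-6-Ar-2-{2-[4-(benzyloxy)-3-methoxyphenyl]ethyl}-4-(tert-butyldimethylsilyloxy)oxane, via alkylzinc iodide 21 (not isolated)
Conditions: Zn dust (I2-activated), LiCl, THF, 40 °C; then 20, Pd(OAc)2 (2 mol %), SPhos (4 mol %), THF, 50 °C
Reagents that add atoms: none
Why: Negishi coupling, in which direct zinc insertion into the primary C–I bond gives an alkylzinc iodide that has no β-heteroatom and tolerates the ethers present, and a palladium catalyst carrying the bulky biarylphosphine SPhos promotes oxidative addition to the electron-rich aryl bromide and reductive elimination ahead of β-hydride elimination, forming the C7–aryl bond.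

Step 13
Reactants: 22 (2S,4R,6S)-6-Ar-2-{2-[4-(benzyloxy)-3-methoxyphenyl]ethyl}-4-(tert-butyldimethylsilyloxy)oxane
Product: 23 (2S,4R,6S)-6-Ar-2-{2-[4-(benzyloxy)-3-methoxyphenyl]ethyl}oxan-4-ol (all-cis)
Conditions: TBAF, THF, 0 °C to rt
Reagents that add atoms: none
Why: Fluoride-mediated desilylation driven by the strong Si–F bond, to which aryl benzyl ethers and the oxane are stable, carried out before the phenols are unmasked so that the catechol never meets basic fluoride.

Step 14
Reactants: 23 (2S,4R,6S)-6-Ar-2-{2-[4-(benzyloxy)-3-methoxyphenyl]ethyl}oxan-4-ol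
Product: 24 5-[(2S,4R,6S)-4-hydroxy-6-[2-(4-hydroxy-3-methoxyphenyl)ethyl]oxan-2-yl]-3-methoxybenzene-1,2-diol (CNP0399218.1)
Conditions: H2 (1 atm), 10% Pd/C, EtOAc/EtOH, rt
Reagents that add atoms: none
Why: Catalytic hydrogenolysis of the three aryl benzyl ethers over Pd/C under neutral conditions, where the benzylic C–O bond of the oxane, lacking acid activation, should react much more slowly, and the three stereocentres are not touched.

Compound list
1 | 3,4-dihydroxy-5-methoxybenzaldehyde (5-hydroxyvanillin) | COc1cc(C=O)cc(O)c1O | starting material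
2 | 3,4-bis(benzyloxy)-5-methoxybenzaldehyde | O=Cc1cc(OCc2ccccc2)c(OCc2ccccc2)c(OC)c1 | intermediate
3 | allylboronic acid pinacol ester | C=CCB1OC(C)(C)C(C)(C)O1 | starting material
4 | 2-{[(1S)-1-Ar-but-3-en-1-yl]oxy}-4,4,5,5-tetramethyl-1,3,2-dioxaborolane | C=CC[C@H](OB1OC(C)(C)C(C)(C)O1)c1cc(OCc2ccccc2)c(OCc2ccccc2)c(OC)c1 | intermediate
5 | (1S)-1-[3,4-bis(benzyloxy)-5-methoxyphenyl]but-3-en-1-ol | C=CC[C@H](O)c1cc(OCc2ccccc2)c(OCc2ccccc2)c(OC)c1 | intermediate
6 | {[(1S)-1-Ar-but-3-en-1-yl]oxy}triethylsilane | C=CC[C@H](O[Si](CC)(CC)CC)c1cc(OCc2ccccc2)c(OCc2ccccc2)c(OC)c1 | intermediate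
7 | (4S)-4-Ar-4-(triethylsilyloxy)butane-1,2-diol (both C2 epimers) | OCC(O)C[C@H](O[Si](CC)(CC)CC)c1cc(OCc2ccccc2)c(OCc2ccccc2)c(OC)c1 | intermediate
8 | (3S)-3-Ar-3-(triethylsilyloxy)propanal | O=CC[C@H](O[Si](CC)(CC)CC)c1cc(OCc2ccccc2)c(OCc2ccccc2)c(OC)c1 | intermediate
9 | (+)-B-allyldiisopinocampheylborane, (+)-Ipc2B(allyl), from (−)-α-pinene | C=CCB([C@H]1C[C@H]2C[C@@H]([C@@H]1C)C2(C)C)[C@H]1C[C@H]2C[C@@H]([C@@H]1C)C2(C)C | starting material
10 | (4R,6S)-6-Ar-6-(triethylsilyloxy)hex-1-en-4-yl diisopinocampheylborinate | C=CC[C@@H](OB([C@H]1C[C@H]2C[C@@H]([C@@H]1C)C2(C)C)[C@H]1C[C@H]2C[C@@H]([C@@H]1C)C2(C)C)C[C@H](O[Si](CC)(CC)CC)c1cc(OCc2ccccc2)c(OCc2ccccc2)c(OC)c1 | intermediate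
11 | (4R,6S)-6-Ar-6-(triethylsilyloxy)hex-1-en-4-ol (1,3-anti) | C=CC[C@@H](O)C[C@H](O[Si](CC)(CC)CC)c1cc(OCc2ccccc2)c(OCc2ccccc2)c(OC)c1 | intermediate
12 | (4R,6S)-6-Ar-4-(tert-butyldimethylsilyloxy)-6-(triethylsilyloxy)hex-1-ene | C=CC[C@@H](O[Si](C)(C)C(C)(C)C)C[C@H](O[Si](CC)(CC)CC)c1cc(OCc2ccccc2)c(OCc2ccccc2)c(OC)c1 | intermediate
13 | (1S,3R)-1-[3,4-bis(benzyloxy)-5-methoxyphenyl]-3-(tert-butyldimethylsilyloxy)hex-5-en-1-ol (1,3-anti) | C=CC[C@@H](O[Si](C)(C)C(C)(C)C)C[C@H](O)c1cc(OCc2ccccc2)c(OCc2ccccc2)c(OC)c1 | intermediate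
14 | carbon monoxide | [C-]#[O+] | starting material
15 | methanol | CO | starting material
16 | methyl 2-[(2R,4R,6S)-6-Ar-4-(tert-butyldimethylsilyloxy)oxan-2-yl]acetate (all-cis) | COC(=O)C[C@H]1C[C@@H](O[Si](C)(C)C(C)(C)C)C[C@@H](c2cc(OCc3ccccc3)c(OCc3ccccc3)c(OC)c2)O1 | intermediate
17 | 2-[(2S,4R,6S)-6-Ar-4-(tert-butyldimethylsilyloxy)oxan-2-yl]ethan-1-ol (all-cis) | OCC[C@H]1C[C@@H](O[Si](C)(C)C(C)(C)C)C[C@@H](c2cc(OCc3ccccc3)c(OCc3ccccc3)c(OC)c2)O1 | intermediate
18 | (2R,4R,6S)-6-Ar-4-(tert-butyldimethylsilyloxy)-2-(2-iodoethyl)oxane (all-cis) | ICC[C@H]1C[C@@H](O[Si](C)(C)C(C)(C)C)C[C@@H](c2cc(OCc3ccccc3)c(OCc3ccccc3)c(OC)c2)O1 | intermediate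
19 | 4-bromo-2-methoxyphenol | COc1cc(Br)ccc1O | starting material
20 | 1-(benzyloxy)-4-bromo-2-methoxybenzene | COc1cc(Br)ccc1OCc1ccccc1 | intermediate
21 | {2-[(2R,4R,6S)-6-Ar-4-(tert-butyldimethylsilyloxy)oxan-2-yl]ethyl}zinc iodide | I[Zn]CC[C@H]1C[C@@H](O[Si](C)(C)C(C)(C)C)C[C@@H](c2cc(OCc3ccccc3)c(OCc3ccccc3)c(OC)c2)O1 | intermediate
22 | (2S,4R,6S)-6-Ar-2-{2-[4-(benzyloxy)-3-methoxyphenyl]ethyl}-4-(tert-butyldimethylsilyloxy)oxane (all-cis) | COc1cc(CC[C@H]2C[C@@H](O[Si](C)(C)C(C)(C)C)C[C@@H](c3cc(OCc4ccccc4)c(OCc4ccccc4)c(OC)c3)O2)ccc1OCc1ccccc1 | intermediate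
23 | (2S,4R,6S)-6-Ar-2-{2-[4-(benzyloxy)-3-methoxyphenyl]ethyl}oxan-4-ol (all-cis) | COc1cc(CC[C@H]2C[C@@H](O)C[C@@H](c3cc(OCc4ccccc4)c(OCc4ccccc4)c(OC)c3)O2)ccc1OCc1ccccc1 | intermediate
24 | 5-[(2S,4R,6S)-4-hydroxy-6-[2-(4-hydroxy-3-methoxyphenyl)ethyl]oxan-2-yl]-3-methoxybenzene-1,2-diol (all-cis) | COc1cc(CC[C@H]2C[C@@H](O)C[C@@H](c3cc(O)c(O)c(OC)c3)O2)ccc1O | target

Total step count: 14. Longest linear sequence: 13 steps (steps 1–10 and 12–14, from 1 to 24); step 11 is a one-step side branch.

Steps most likely to fail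

Step 8. The carbonylation may stall, so that β-hydride elimination or Wacker-type oxidation of the alkene competes, or the acid formed may cause solvolysis at the benzylic carbinol and loss of the silyl ether. The fallback sets out from 13 and closes the ring by conjugate addition instead of oxypalladation. Cross-metathesis of 13 with methyl acrylate (second-generation Grubbs catalyst, CH2Cl2, 40 °C) should give methyl (2E,5R,7S)-7-Ar-5-(tert-butyldimethylsilyloxy)-7-hydroxyhept-2-enoate F1. Intramolecular oxa-Michael addition of the C1 hydroxyl under equilibrating conditions (catalytic KOt-Bu, THF, −20 °C to rt) should then give the all-equatorial oxane, and the route is rejoined at 16.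

Step 12. Zinc insertion into the iodide may be sluggish or incomplete, and the organozinc may be lost by protonolysis or homocoupling before it transmetallates. The fallback reverses the polarity of the coupling. Bromide 20 is converted with Mg turnings in THF into [4-(benzyloxy)-3-methoxyphenyl]magnesium bromide F2, which is coupled with iodide 18 in an iron-catalysed Kumada-type reaction (FeCl3 5 mol %, TMEDA, THF, 0 °C). The route is rejoined at 22.

Step 5. Facial selectivity of the allyl transfer may be insufficient, or aldehyde 8 may lose silanol by β-elimination before it is allylated. The fallback sets C3 by substrate-controlled hydride delivery instead of reagent-controlled allylation. It sets out from 8: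
- AllylMgBr in THF at −78 °C should give (6S)-6-Ar-6-(triethylsilyloxy)hex-1-en-4-ol F3 as a mixture of C4 epimers.
- Buffered Dess–Martin oxidation should give (1S)-1-Ar-1-(triethylsilyloxy)hex-5-en-3-one F4.
- HF·pyridine in THF/pyridine should release (1S)-1-Ar-1-hydroxyhex-5-en-3-one F5.
- Evans–Tishchenko reduction (SmI2 0.3 equiv, benzaldehyde, THF, −10 °C) delivers hydride within the samarium-bound hemiacetal and should give the anti product (1S,3R)-1-Ar-3-hydroxyhex-5-en-1-yl benzoate F6, with C3–OH free and C1–O acylated.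
- Silylation (TBSOTf, 2,6-lutidine) should give (1S,3R)-1-Ar-3-(tert-butyldimethylsilyloxy)hex-5-en-1-yl benzoate F7.
- Methanolysis of the benzoate (K2CO3, MeOH) rejoins the route at 13.

Further compounds
F1 | step 8 | methyl (2E,5R,7S)-7-Ar-5-(tert-butyldimethylsilyloxy)-7-hydroxyhept-2-enoate | COC(=O)/C=C/C[C@@H](O[Si](C)(C)C(C)(C)C)C[C@H](O)c1cc(OCc2ccccc2)c(OCc2ccccc2)c(OC)c1
F2 | step 12 | [4-(benzyloxy)-3-methoxyphenyl]magnesium bromide | COc1cc([Mg]Br)ccc1OCc1ccccc1
F3 | step 5 | (6S)-6-Ar-6-(triethylsilyloxy)hex-1-en-4-ol (C4 epimers) | C=CCC(O)C[C@H](O[Si](CC)(CC)CC)c1cc(OCc2ccccc2)c(OCc2ccccc2)c(OC)c1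
F4 | step 5 | (1S)-1-Ar-1-(triethylsilyloxy)hex-5-en-3-one | C=CCC(=O)C[C@H](O[Si](CC)(CC)CC)c1cc(OCc2ccccc2)c(OCc2ccccc2)c(OC)c1
F5 | step 5 | (1S)-1-Ar-1-hydroxyhex-5-en-3-one | C=CCC(=O)C[C@H](O)c1cc(OCc2ccccc2)c(OCc2ccccc2)c(OC)c1
F6 | step 5 | (1S,3R)-1-Ar-3-hydroxyhex-5-en-1-yl benzoate | C=CC[C@@H](O)C[C@H](OC(=O)c1ccccc1)c1cc(OCc2ccccc2)c(OCc2ccccc2)c(OC)c1
F7 | step 5 | (1S,3R)-1-Ar-3-(tert-butyldimethylsilyloxy)hex-5-en-1-yl benzoate | C=CC[C@@H](O[Si](C)(C)C(C)(C)C)C[C@H](OC(=O)c1ccccc1)c1cc(OCc2ccccc2)c(OCc2ccccc2)c(OC)c1
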